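**Retrosynthetic overview** (target numbered as spiro[5.5]undecane: C1(=O)–C2(Me)=C3(OMe)–C4Me2–C5(=O)–C6(spiro)–C7H(iPr)–C8H2–C9H=C10(homoprenyl)–C11H2)
1. The C6–C11 bond is made last by a Claisen shift in the 2‑alkenyl‑dihydropyran 20; this closes the cyclohexene, puts the homoprenyl carbon C10 next to C11 (the orientation a myrcene Diels–Alder reaction disfavours) and relays the pyran C2 configuration to C6.
2. In 20 the C1 oxygen is the pyran enol‑ether oxygen, so the two carbonyls that make C6 stereogenic (C1, conjugated with C2(Me)=C3(OMe), and C5, next to C4Me2) are chemically different when the C–C bond forms; 20 comes from phenol 18 by ortho C‑methylation (dearomatisation, creates C4Me2).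
3. The 2,4‑trans chromane 18 comes from lactol 16 and alkenyltrifluoroborate 13 (from ketone 6); 16 comes from the mirror‑symmetric resorcinol 5 and enal 14 by organocatalytic Friedel–Crafts alkylation/lactolisation, which sets C7 and cannot give pyran regioisomers; 5 comes from acetophenone 1.
4. Ring order: arene (bought) → pyran (step 5) → cyclohexadienone by dearomatisation (step 7) → cyclohexene with opening of the pyran (step 8).

Key step: step 8

Remark: by CIP analysis the target is (6R,7S), with the isopropyl group cis to the C1 carbonyl (the one conjugated with the enol ether).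
Assumption: (S)‑α,α‑diphenylprolinol trimethylsilyl ether is taken to give the (S) centre in step 5 by the usual shielding model for E‑iminium ions; the (R)‑catalyst would be used if the opposite sense were found.

**Step 1**
Reactants: 1 1-(2,6-dihydroxy-4-methoxyphenyl)ethan-1-one; 2 iodomethane
Product: 4 1-(2,6-dihydroxy-4-methoxy-3,5-dimethylphenyl)ethan-1-one, via mono-C-methyl ketone 3 (not isolated)
Conditions: NaOMe (2.2 equiv), MeI (2.1 equiv), MeOH, 0 °C → reflux
Reagents that add atoms: iodomethane (2), CI
Why: Nuclear C‑methylation of a polyhydroxyacetophenone in a protic medium: the two ring C–H positions each lie ortho/para to three oxygen donors and should take one methyl group each, the stoichiometry stopping the reaction at the aromatic stage; no stereocentre.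

**Step 2**
Reactants: 4 1-(2,6-dihydroxy-4-methoxy-3,5-dimethylphenyl)ethan-1-one
Product: 5 5-methoxy-4,6-dimethylbenzene-1,3-diol
Conditions: 85% H3PO4, 110 °C, N2
Reagents that add atoms: none
Why: Acid‑mediated protodeacylation (retro‑Friedel–Crafts): ipso protonation is favoured by two ortho hydroxyls and the para methoxy group, the acetyl group leaves as acetic acid, and the aryl methyl ether should survive the non‑nucleophilic acid.

**Step 3**
Reactants: 6 6-methylhept-5-en-2-one; 7 N-phenylbis(trifluoromethanesulfonimide)
Product: 9 6-methylhepta-1,5-dien-2-yl trifluoromethanesulfonate, via lithium enolate 8 (not isolated)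
Conditions: LDA, THF, −78 °C; then PhNTf2, −78 → 0 °C; aq. NH4Cl
Reagents that add atoms: N-phenylbis(trifluoromethanesulfonimide) (7), O=S(=O)(N(c1ccccc1)S(=O)(=O)C(F)(F)F)C(F)(F)F
Why: Kinetic deprotonation of the methyl ketone at CH3 and O‑triflation of the terminal enolate (enol triflate formation) should give the 1,1‑disubstituted alkenyl triflate; no stereocentre.

**Step 4**
Reactants: 9 6-methylhepta-1,5-dien-2-yl trifluoromethanesulfonate; 10 bis(pinacolato)diboron; 11 potassium hydrogen difluoride
Product: 13 potassium trifluoro(6-methylhepta-1,5-dien-2-yl)borate, via pinacol boronate 12 (not isolated)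
Conditions: B2pin2, PdCl2(PPh3)2 (3 mol%), PPh3, KOPh, PhMe, 50 °C; then aq. KHF2, MeOH, rt
Reagents that add atoms: bis(pinacolato)diboron (10), CC1(C)OB(OC1(C)C)B1OC(C)(C)C(C)(C)O1; potassium hydrogen difluoride (11), [K+].F.[F-]
Why: Miyaura borylation of an alkenyl triflate followed by exchange of the pinacol ester with KHF2 should give the bench‑stable alkenyltrifluoroborate with the alkene position unchanged.

**Step 5**
Reactants: 5 5-methoxy-4,6-dimethylbenzene-1,3-diol; 14 (E)-4-methylpent-2-enal
Product: 16 (4S)-7-methoxy-6,8-dimethyl-4-(propan-2-yl)chromane-2,5-diol (both C2 anomers), via open-chain aldehyde 15 (not isolated)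
Conditions: (S)‑α,α‑diphenylprolinol TMS ether (20 mol%), PhCO2H (20 mol%), PhMe, 0 °C → rt
Reagents that add atoms: (E)-4-methylpent-2-enal (14), CC(C)/C=C/C=O
Why: Iminium‑catalysed asymmetric Friedel–Crafts alkylation/hemiacetalisation of a hydroxyarene with an enal: the only ring C–H of 5 adds to C3 of the E‑iminium ion on the face left open by the CPh2(OTMS) group, which should set the (S) isopropyl‑bearing centre, and either of the two equivalent hydroxyls closes the same lactol.

**Step 6**
Reactants: 16 (4S)-7-methoxy-6,8-dimethyl-4-(propan-2-yl)chromane-2,5-diol; 13 potassium trifluoro(6-methylhepta-1,5-dien-2-yl)borate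
Product: 18 (2S,4S)-7-methoxy-6,8-dimethyl-2-(6-methylhepta-1,5-dien-2-yl)-4-(propan-2-yl)chroman-5-ol, via oxocarbenium ion 17 (not isolated)
Conditions: BF3·OEt2 (3 equiv), CH2Cl2/MeCN, −40 → 0 °C
Reagents that add atoms: potassium trifluoro(6-methylhepta-1,5-dien-2-yl)borate (13), [K+].C=C(CCC=C(C)C)[B-](F)(F)F
Why: BF3‑promoted ionisation of the lactol and alkenyl transfer from the organotrifluoroborate (oxocarbenium alkenylation): peri strain with the C5 oxygen holds the 4‑isopropyl group pseudo‑axial, so the alkenyl group should enter C2 from the opposite face and give the 2,4‑trans (2S) chromane; the fully substituted arene cannot undergo Friedel–Crafts side reactions.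

**Step 7**
Reactants: 18 (2S,4S)-7-methoxy-6,8-dimethyl-2-(6-methylhepta-1,5-dien-2-yl)-4-(propan-2-yl)chroman-5-ol; 2 iodomethane
Product: 20 (2S,4S)-7-methoxy-6,6,8-trimethyl-2-(6-methylhepta-1,5-dien-2-yl)-4-(propan-2-yl)-2,3,4,6-tetrahydro-5H-chromen-5-one, via lithium phenolate 19 (not isolated)
Conditions: LiHMDS (1.05 equiv), PhMe, 0 °C; then MeI (5 equiv), 0 → 40 °C
Reagents that add atoms: iodomethane (2), CI
Why: Alkylative dearomatisation of a phenolate: in toluene the tight Li–O ion pair should direct MeI to the ortho carbon C6 (activated by three oxygens, less hindered than the ring‑fusion carbon C4a), which turns C6 into CMe2 and C5–O into a ketone and leaves the pyran oxygen as a fixed enol ether on C8a; C2 and C4 are untouched.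

**Step 8**
Reactants: 20 (2S,4S)-7-methoxy-6,6,8-trimethyl-2-(6-methylhepta-1,5-dien-2-yl)-4-(propan-2-yl)-2,3,4,6-tetrahydro-5H-chromen-5-one
Product: 21 (6R,7S)-3-methoxy-2,4,4-trimethyl-10-(4-methylpent-3-en-1-yl)-7-(propan-2-yl)spiro[5.5]undeca-2,9-diene-1,5-dione
Conditions: PhMe (degassed, 0.02 M), BHT (cat.), sealed tube, 170 °C
Reagents that add atoms: none
Why: Concerted [3,3]-sigmatropic (Claisen) shift of the allyl vinyl ether C4a=C8a–O1–C2–C(R)=CH2: the exocyclic CH2 bonds to C4a while C2–O1 breaks, so C8a becomes the ring ketone, C4a the spiro carbon and C2 the CH of the new trisubstituted alkene. The closest known reaction type is the thermal Claisen rearrangement of 2-alkenyl-3,4-dihydro-2H-pyrans to cyclohex-3-enyl ketones, which also turns hetero-Diels–Alder adducts of 2-alkylidene-1,3-diones into spiro diones. The cyclohexene closes through a boat-like six-membered transition state inscribed in the pyran ring (a bicyclo[2.2.2]octane-like array), suprafacial on the enol ether and on the allyl unit, and no other ring is formed. The spiro stereocentre is set by C2: the alkenyl group can reach C4a only on the ring face on which it stands, which is trans to the isopropyl group, and since the carbon that loses the ether oxygen (C8a) is the one that bears C(Me)=C(OMe), the isopropyl group should end cis to that carbonyl, which is (6R) next to the untouched (7S) centre. The step needs [3,3] periselectivity over heterolysis of the allylic C–O bond and over retro-hetero-Diels–Alder cleavage, both of which would erase the chirality transfer; an apolar, acid-free medium at the lowest effective temperature favours the concerted path, and the new C=O bond, with a vinylogous ester kept on the C8a side, provides the driving force. Regiochemistry is not an issue, because the position of the alkene (homoprenyl carbon next to the spiro CH2) is fixed by the connectivity of the allyl unit.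

**Compound list**
1 | 1-(2,6-dihydroxy-4-methoxyphenyl)ethan-1-one | CC(=O)c1c(O)cc(OC)cc1O | starting material
2 | iodomethane | CI | starting material
3 | 1-(2,6-dihydroxy-4-methoxy-3-methylphenyl)ethan-1-one | CC(=O)c1c(O)cc(OC)c(C)c1O | intermediate
4 | 1-(2,6-dihydroxy-4-methoxy-3,5-dimethylphenyl)ethan-1-one | CC(=O)c1c(O)c(C)c(OC)c(C)c1O | intermediate
5 | 5-methoxy-4,6-dimethylbenzene-1,3-diol | COc1c(C)c(O)cc(O)c1C | intermediate
6 | 6-methylhept-5-en-2-one | CC(=O)CCC=C(C)C | starting material
7 | N-phenylbis(trifluoromethanesulfonimide) | O=S(=O)(N(c1ccccc1)S(=O)(=O)C(F)(F)F)C(F)(F)F | starting material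
8 | lithium 6-methylhepta-1,5-dien-2-olate | [Li+].[O-]C(=C)CCC=C(C)C | intermediate
9 | 6-methylhepta-1,5-dien-2-yl trifluoromethanesulfonate | C=C(CCC=C(C)C)OS(=O)(=O)C(F)(F)F | intermediate
10 | bis(pinacolato)diboron | CC1(C)OB(OC1(C)C)B1OC(C)(C)C(C)(C)O1 | starting material
11 | potassium hydrogen difluoride | [K+].F.[F-] | starting material
12 | 4,4,5,5-tetramethyl-2-(6-methylhepta-1,5-dien-2-yl)-1,3,2-dioxaborolane | C=C(CCC=C(C)C)B1OC(C)(C)C(C)(C)O1 | intermediate
13 | potassium trifluoro(6-methylhepta-1,5-dien-2-yl)borate | [K+].C=C(CCC=C(C)C)[B-](F)(F)F | intermediate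
14 | (E)-4-methylpent-2-enal | CC(C)/C=C/C=O | starting material
15 | (3S)-3-(2,6-dihydroxy-4-methoxy-3,5-dimethylphenyl)-4-methylpentanal | CC(C)[C@H](CC=O)c1c(O)c(C)c(OC)c(C)c1O | intermediate
16 | (4S)-7-methoxy-6,8-dimethyl-4-(propan-2-yl)chromane-2,5-diol (both C2 anomers) | OC1C[C@@H](C(C)C)c2c(O)c(C)c(OC)c(C)c2O1 | intermediate
17 | (4S)-5-hydroxy-7-methoxy-6,8-dimethyl-4-(propan-2-yl)-3,4-dihydrochromenylium (cyclic oxocarbenium ion) | CC(C)[C@@H]1CC=[O+]c2c(C)c(OC)c(C)c(O)c12 | intermediate
18 | (2S,4S)-7-methoxy-6,8-dimethyl-2-(6-methylhepta-1,5-dien-2-yl)-4-(propan-2-yl)chroman-5-ol | C=C(CCC=C(C)C)[C@@H]1C[C@@H](C(C)C)c2c(O)c(C)c(OC)c(C)c2O1 | intermediate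
19 | lithium (2S,4S)-7-methoxy-6,8-dimethyl-2-(6-methylhepta-1,5-dien-2-yl)-4-(propan-2-yl)chroman-5-olate | [Li+].C=C(CCC=C(C)C)[C@@H]1C[C@@H](C(C)C)c2c([O-])c(C)c(OC)c(C)c2O1 | intermediate
20 | (2S,4S)-7-methoxy-6,6,8-trimethyl-2-(6-methylhepta-1,5-dien-2-yl)-4-(propan-2-yl)-2,3,4,6-tetrahydro-5H-chromen-5-one | C=C(CCC=C(C)C)[C@@H]1C[C@@H](C(C)C)C2=C(O1)C(C)=C(OC)C(C)(C)C2=O | intermediate
21 | (6R,7S)-3-methoxy-2,4,4-trimethyl-10-(4-methylpent-3-en-1-yl)-7-(propan-2-yl)spiro[5.5]undeca-2,9-diene-1,5-dione | COC1=C(C)C(=O)[C@]2(CC(CCC=C(C)C)=CC[C@H]2C(C)C)C(=O)C1(C)C | target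

**Step count**
Total: 8 steps. Longest linear sequence: 6 steps (1, 2, 5, 6, 7, 8 from compound 1); steps 3 and 4 make the side-chain reagent.

**Steps most likely to fail**

Step 8. Heterolysis of the allylic C2–O1 bond, or retro-hetero-Diels–Alder cleavage to the achiral alkylidene dione and myrcene, may outrun the concerted shift; this would erode the transfer of configuration to C6 and could open the way to the regioisomeric Diels–Alder adduct. The fallback sets out from 20 and makes the same C–C bond by a stepwise, metal-mediated route instead of a pericyclic one: the Pd(0)-catalysed O-to-C allyl transposition of allyl enol ethers of 1,3-dicarbonyl compounds (Pd(PPh3)4, THF, 25–40 °C). Oxidative addition into the allylic C–O bond should give a π-allylpalladium dienolate zwitterion that closes at the CH2 terminus to the six-membered ring and so returns directly to 21. This runs far below the temperature of the cycloreversion but does not guarantee the spiro configuration, so the C6 epimer would have to be removed by chromatography. It makes no new compound on the way (F0).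

Step 7. O-Methylation of the phenolate, or attack at the para carbon C8, may compete with C-methylation at C6; the para pathway would lead after step 8 to the C6 epimer of the target. The fallback sets out from 18 and delivers the carbon to C6 by an ortho-specific [2,3]-sigmatropic route. The Corey–Kim reagent (NCS, Me2S, CH2Cl2, −40 °C; then Et3N) should give an aryloxysulfonium ylide that rearranges to the less hindered ortho carbon and, because that carbon is substituted, stops at the dienone (2S,4S)-7-methoxy-6,8-dimethyl-2-(6-methylhepta-1,5-dien-2-yl)-6-[(methylsulfanyl)methyl]-4-(propan-2-yl)-2,3,4,6-tetrahydro-5H-chromen-5-one F1 (mixture at C6). Desulfurisation with acetone-deactivated Raney nickel (THF, 0 °C) then returns to 20; the 1,1-disubstituted alkene is the group to watch in this operation.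

Step 6. Facial selectivity at C2 of the oxocarbenium ion may be poor, or the cation may be captured by the trisubstituted alkene of the reagent (Prins-type cyclisation). The fallback sets out from 16 and enol triflate 9, so that step 4 is not needed. Nozaki–Hiyama–Kishi coupling (CrCl2, cat. NiCl2, DMF, rt) with the open-chain aldehyde tautomer should give the allylic alcohol 2-[(3S)-5-hydroxy-2,10-dimethyl-6-methylideneundec-9-en-3-yl]-5-methoxy-4,6-dimethylbenzene-1,3-diol F2 as a mixture of carbinol epimers. Intramolecular Mitsunobu etherification (PPh3, DIAD, THF, 0 °C), in which either phenolic hydroxyl gives the same chromane, closes the pyran with inversion and returns to 18 after chromatographic separation from its 2,4-cis isomer.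

**Further compounds**
F0 | step 8 | none | none
F1 | step 7 | (2S,4S)-7-methoxy-6,8-dimethyl-2-(6-methylhepta-1,5-dien-2-yl)-6-[(methylsulfanyl)methyl]-4-(propan-2-yl)-2,3,4,6-tetrahydro-5H-chromen-5-one (C6 epimers) | C=C(CCC=C(C)C)[C@@H]1C[C@@H](C(C)C)C2=C(O1)C(C)=C(OC)C(C)(CSC)C2=O
F2 | step 6 | 2-[(3S)-5-hydroxy-2,10-dimethyl-6-methylideneundec-9-en-3-yl]-5-methoxy-4,6-dimethylbenzene-1,3-diol (carbinol epimers) | CC(C)[C@H](CC(O)C(=C)CCC=C(C)C)c1c(O)c(C)c(OC)c(C)c1O
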